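The cyclohexane ring hides two homoallylic-alcohol retrons: carbinol C6 next to C5 with its C(=CH2)CH2OH arm, and acyloxy carbon C8 next to C7 with its acrylic acid arm (elemane numbering; C10 is the quaternary carbon, C9 the CH2). Both ring bonds C5–C6 and C7–C8 are cut. In one flask an acyclic aldehyde holding C8–C9–C10–C5=C4 and a C6–C7 linchpin, a γ-acetal 2-(tert-butoxycarbonyl)allylboronate, are joined by catalyst-controlled allylboration, the acetal is unmasked, and a type-one carbonyl-ene cyclisation closes the ring, setting C5 to C8 and both exo-methylene groups. C10 comes from a copper-catalysed allylic substitution.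

Key step: step 9

Remarks on the chemistry
- Atom numbers in the Why lines follow the elemane skeleton: C4/C3/C15 are the hydroxypropenyl arm on C5, and C11/C13/C12 are the acrylic acid arm on C7. CIP descriptors in the names use IUPAC locants; at the acrylate-bearing ring carbon the descriptor changes between some intermediates only because substituent priorities change.
- Assumption: 2-[bis(2,2,2-trifluoroethoxy)phosphoryl]propanoic acid (19) and 2-oxoethyl acetate (21) are treated as purchasable reagents.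

Step 1
Reactants: 1 tert-butyl(but-3-yn-1-yloxy)dimethylsilane
Product: 3 (2E)-5-{[tert-butyl(dimethyl)silyl]oxy}-3-methylpent-2-en-1-ol, via alkenyldimethylalane 2 (not isolated)
Conditions: Me3Al, Cp2ZrCl2 (20 mol%), CH2Cl2, 0 → 23 °C; then (CH2O)n, 0 → 23 °C; aq. KNaC4H4O6 work-up
Reagents that add atoms: trimethylaluminium C[Al](C)C; paraformaldehyde (as formaldehyde) C=O
Why: Zirconium-catalysed syn-carboalumination of the terminal alkyne (Negishi carboalumination) places methyl on the internal carbon and aluminium cis to it, and the alkenyl–aluminium bond is hydroxymethylated with retention, which fixes the E geometry without forming a stereocentre.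

Step 2
Reactants: 3 (2E)-5-{[tert-butyl(dimethyl)silyl]oxy}-3-methylpent-2-en-1-ol
Product: 4 (2E)-5-{[tert-butyl(dimethyl)silyl]oxy}-3-methylpent-2-en-1-yl diethyl phosphate
Conditions: ClP(O)(OEt)2, Et3N, 4-(dimethylamino)pyridine (10 mol%), CH2Cl2, 0 °C
Reagents that add atoms: diethyl chlorophosphate CCOP(=O)(Cl)OCC
Why: O-Phosphorylation of the primary allylic alcohol under nucleophilic catalysis installs the leaving group for a copper-catalysed SN2′ substitution without touching the silyl ether or the alkene geometry.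

Step 3
Reactants: 4 (2E)-5-{[tert-butyl(dimethyl)silyl]oxy}-3-methylpent-2-en-1-yl diethyl phosphate; 5 tert-butyl(diphenyl)(prop-2-yn-1-yloxy)silane
Product: 7 tert-butyl{[(3R,4E)-6-{[tert-butyl(diphenyl)silyl]oxy}-3-ethenyl-3,5-dimethylhex-4-en-1-yl]oxy}dimethylsilane, via alkenyldimethylalane 6 (not isolated)
Conditions: 5, Me3Al, Cp2ZrCl2 (20 mol%), CH2Cl2, 0 → 23 °C, excess Me3Al removed in vacuo; then 4, CuCl2·2H2O (5 mol%), zwitterionic (4S,5S)-1-(2,6-diethylphenyl)-4,5-diphenyl-3-(2-sulfonatophenyl)-4,5-dihydro-1H-imidazol-3-ium (carbene precursor, 5.5 mol%; or its enantiomer, whichever delivers 3R), THF, −15 °C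
Reagents that add atoms: trimethylaluminium C[Al](C)C
Why: In this enantioselective copper-catalysed allylic substitution (SN2′) with an alkenylaluminium reagent, the carbene–copper alkenyl species formed from alane 6 with retention of its E geometry attacks the methyl-bearing alkene carbon anti to the phosphate while the chiral bidentate carbene selects the alkene face, which should set the all-carbon quaternary centre (3R, the later C10) and release the vinyl group.

Step 4
Reactants: 7 tert-butyl{[(3R,4E)-6-{[tert-butyl(diphenyl)silyl]oxy}-3-ethenyl-3,5-dimethylhex-4-en-1-yl]oxy}dimethylsilane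
Product: 8 (3R,4E)-6-{[tert-butyl(diphenyl)silyl]oxy}-3-ethenyl-3,5-dimethylhex-4-en-1-ol
Conditions: pyridinium p-toluenesulfonate (20 mol%), MeOH/CH2Cl2, 23 °C
Reagents that add atoms: none
Why: Acid-catalysed methanolysis of silyl ethers discriminates by steric bulk, so the primary tert-butyldimethylsilyl ether should be cleaved while the far more acid-stable tert-butyldiphenylsilyl ether and the quaternary stereocentre are untouched.

Step 5
Reactants: 8 (3R,4E)-6-{[tert-butyl(diphenyl)silyl]oxy}-3-ethenyl-3,5-dimethylhex-4-en-1-ol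
Product: 9 (3R,4E)-6-{[tert-butyl(diphenyl)silyl]oxy}-3-ethenyl-3,5-dimethylhex-4-enal
Conditions: DMP, CH2Cl2, 0 → 23 °C
Reagents that add atoms: none
Why: Dess–Martin oxidation converts the primary alcohol into the aldehyde under mild conditions, and since the β-carbon is quaternary no stereocentre can epimerise and neither alkene can move into conjugation.

Step 6
Reactants: 10 2,2-dimethoxyacetaldehyde; 11 tert-butyl prop-2-enoate
Product: 12 tert-butyl 3-hydroxy-4,4-dimethoxy-2-methylidenebutanoate (racemic)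
Conditions: 1,4-diazabicyclo[2.2.2]octane (1 equiv), 1,4-dioxane/H2O, 23 °C
Reagents that add atoms: none
Why: In this Morita–Baylis–Hillman reaction the amine–acrylate zwitterion adds to the reactive glyoxal monoacetal and the amine is then eliminated, giving a racemic allylic alcohol whose stereocentre is erased two steps later.

Step 7
Reactants: 12 tert-butyl 3-hydroxy-4,4-dimethoxy-2-methylidenebutanoate
Product: 13 tert-butyl 3-(acetyloxy)-4,4-dimethoxy-2-methylidenebutanoate (racemic)
Conditions: Ac2O, pyridine, 4-(dimethylamino)pyridine (5 mol%), CH2Cl2, 0 °C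
Reagents that add atoms: acetic anhydride CC(=O)OC(C)=O
Why: Acetylation of the secondary allylic alcohol under nucleophilic catalysis turns the hydroxyl into the leaving group for the SN2′ borylation, and the stereocentre is of no consequence.

Step 8
Reactants: 13 tert-butyl 3-(acetyloxy)-4,4-dimethoxy-2-methylidenebutanoate
Product: 14 tert-butyl (2E)-4,4-dimethoxy-2-[(4,4,5,5-tetramethyl-1,3,2-dioxaborolan-2-yl)methyl]but-2-enoate
Conditions: B2pin2, CuCl (10 mol%), LiCl, KOAc, DMF, 23 °C
Reagents that add atoms: bis(pinacolato)diboron CC1(C)OB(OC1(C)C)B1OC(C)(C)C(C)(C)O1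
Why: Copper-mediated SN2′ borylation of the Morita–Baylis–Hillman acetate delivers boron to the methylene terminus and should give the preferred trisubstituted alkene with the acetal carbon trans to the ester and cis to CH2B, the geometry that later translates into the syn adduct.

Step 9
Reactants: 9 (3R,4E)-6-{[tert-butyl(diphenyl)silyl]oxy}-3-ethenyl-3,5-dimethylhex-4-enal; 14 tert-butyl (2E)-4,4-dimethoxy-2-[(4,4,5,5-tetramethyl-1,3,2-dioxaborolan-2-yl)methyl]but-2-enoate
Product: 18 tert-butyl 2-[(1R,2R,3S,4R,6R)-3-(3-{[tert-butyl(diphenyl)silyl]oxy}prop-1-en-2-yl)-4-ethenyl-2,6-dihydroxy-4-methylcyclohexyl]prop-2-enoate, via allylboration borate 15 (not isolated), via aldehyde borate 16 (not isolated), via cyclised borate 17 (not isolated)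
Conditions: (S)-3,3′-bis(2,4,6-triisopropylphenyl)-1,1′-binaphthyl-2,2′-diyl hydrogen phosphate (10 mol%), toluene, −30 → 0 °C; then Sc(OTf)3 (20 mol%), acetone (10 equiv), 4 Å MS, CH2Cl2, 0 → 23 °C; aq. NaHCO3 work-up
Reagents that add atoms: none
Why: Proposed new method: the phosphoric acid hydrogen-bonds to a boronate oxygen of 14 and the aldehyde of 9 is allylated through a closed chair (Zimmerman–Traxler) transition state, which forms C7–C8 and moves the alkene to C11=C13; Sc(OTf)3-catalysed acetal exchange with acetone then frees the C6 aldehyde, which the C5=C4 alkene attacks in a type-one intramolecular carbonyl-ene reaction that forms C5–C6, creates the C4=C3 methylene and leaves the C6 hydroxyl. The closest known reactions are the Brønsted- and Lewis-acid-catalysed allylboration of aldehydes with 2-alkoxycarbonyl allylboronates, the chiral-phosphoric-acid-catalysed allylboration with pinacol allylboronates, and the Lewis-acid ene cyclisation of citronellal to isopulegol, but their union in one flask on a γ-acetal boronate is without precedent. Only the cyclohexane is closed, by 6-exo-trig attack of alkene carbon C5 on the carbonyl carbon C6 through a chair. C8 is set by the catalyst (Si-face attack, independent of the remote C10), C7 by the boronate geometry (acetal carbon cis to CH2B, hence axial in the chair, giving the syn adduct), and C5 and C6 by the ene step, in which hydrogen can be delivered only from the C-methyl cis to C10, which enforces the cis C4/O6 relationship, while the chair that keeps the C8 borate equatorial and avoids a triaxial C6=O/C8–O/vinyl array puts O6 trans to the C7 arm. The step needs allylation of the aliphatic aldehyde before the second aldehyde exists (secured by the acetal, which is inert to the phosphoric acid), hydrogen transfer from CH3 and not from CH2OSi (secured by the deactivated, shielded silyloxymethyl group, as in ene reactions of methallyl ethers), and an O8 that neither chelates nor lactonises (secured by the pinacol borate cap and the tert-butyl ester).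

Step 10
Reactants: 18 tert-butyl 2-[(1R,2R,3S,4R,6R)-3-(3-{[tert-butyl(diphenyl)silyl]oxy}prop-1-en-2-yl)-4-ethenyl-2,6-dihydroxy-4-methylcyclohexyl]prop-2-enoate; 19 2-[bis(2,2,2-trifluoroethoxy)phosphoryl]propanoic acid
Product: 20 tert-butyl 2-[(1S,2R,3S,4R,6R)-6-({2-[bis(2,2,2-trifluoroethoxy)phosphoryl]propanoyl}oxy)-3-(3-{[tert-butyl(diphenyl)silyl]oxy}prop-1-en-2-yl)-4-ethenyl-2-hydroxy-4-methylcyclohexyl]prop-2-enoate (epimer mixture at the phosphonate-bearing carbon)
Conditions: EDC·HCl, 4-(dimethylamino)pyridine (10 mol%), CH2Cl2, 0 °C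
Reagents that add atoms: none
Why: Carbodiimide (Steglich) esterification should acylate the equatorial C8 hydroxyl, which has a CH2 neighbour, in preference to the axial C6 hydroxyl, which is flanked by two branched carbons and syn-axial to the C10 methyl; no ring stereocentre changes and the new phosphonate-bearing carbon is an inconsequential epimer mixture.

Step 11
Reactants: 20 tert-butyl 2-[(1S,2R,3S,4R,6R)-6-({2-[bis(2,2,2-trifluoroethoxy)phosphoryl]propanoyl}oxy)-3-(3-{[tert-butyl(diphenyl)silyl]oxy}prop-1-en-2-yl)-4-ethenyl-2-hydroxy-4-methylcyclohexyl]prop-2-enoate; 21 2-oxoethyl acetate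
Product: 22 tert-butyl 2-[(1S,2R,3S,4R,6R)-6-{[(2Z)-4-(acetyloxy)-2-methylbut-2-enoyl]oxy}-3-(3-{[tert-butyl(diphenyl)silyl]oxy}prop-1-en-2-yl)-4-ethenyl-2-hydroxy-4-methylcyclohexyl]prop-2-enoate
Conditions: KN(SiMe3)2, 18-crown-6, THF, −78 °C; then 21, −78 °C
Reagents that add atoms: none
Why: In this Still–Gennari olefination the potassium salt of the bis(trifluoroethyl) phosphonate adds to the aldehyde and the electron-poor phosphonate collapses under kinetic control to the Z-trisubstituted enoate (ester cis to CH2OAc), while the 1,3-trans disposition of O6 and O8 prevents acyl migration and no stereocentre is formed.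

Step 12
Reactants: 22 tert-butyl 2-[(1S,2R,3S,4R,6R)-6-{[(2Z)-4-(acetyloxy)-2-methylbut-2-enoyl]oxy}-3-(3-{[tert-butyl(diphenyl)silyl]oxy}prop-1-en-2-yl)-4-ethenyl-2-hydroxy-4-methylcyclohexyl]prop-2-enoate
Product: 24 2-[(1S,2R,3S,4R,6R)-6-{[(2Z)-4-(acetyloxy)-2-methylbut-2-enoyl]oxy}-4-ethenyl-2-hydroxy-3-(3-hydroxyprop-1-en-2-yl)-4-methylcyclohexyl]prop-2-enoic acid (CNP0261293.1), via bis-trimethylsilyl intermediate 23 (not isolated)
Conditions: TMSOTf, 2,6-lutidine, CH2Cl2, 0 °C; then HF·pyridine, pyridine, THF, 0 → 23 °C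
Reagents that add atoms: none
Why: Silyl-triflate cleavage of the tert-butyl ester (loss of isobutene to the trimethylsilyl ester) followed by fluoride desilylation should remove all protecting groups under non-basic conditions that spare the acetate and the Z-enoate, and the trans-diaxial C6–OH and C7 arm of the preferred chair disfavour lactonisation, so no stereocentre is affected.

Compound list
1 | tert-butyl(but-3-yn-1-yloxy)dimethylsilane | C#CCCO[Si](C)(C)C(C)(C)C | starting material
2 | [(1E)-4-{[tert-butyl(dimethyl)silyl]oxy}-2-methylbut-1-en-1-yl]dimethylalane | C[Al](C)/C=C(\C)CCO[Si](C)(C)C(C)(C)C | intermediate (not isolated)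
3 | (2E)-5-{[tert-butyl(dimethyl)silyl]oxy}-3-methylpent-2-en-1-ol | OC/C=C(\C)CCO[Si](C)(C)C(C)(C)C | intermediate
4 | (2E)-5-{[tert-butyl(dimethyl)silyl]oxy}-3-methylpent-2-en-1-yl diethyl phosphate | CCOP(=O)(OCC)OC/C=C(\C)CCO[Si](C)(C)C(C)(C)C | intermediate
5 | tert-butyl(diphenyl)(prop-2-yn-1-yloxy)silane | C#CCO[Si](c1ccccc1)(c1ccccc1)C(C)(C)C | starting material
6 | [(1E)-3-{[tert-butyl(diphenyl)silyl]oxy}-2-methylprop-1-en-1-yl]dimethylalane | C[Al](C)/C=C(\C)CO[Si](c1ccccc1)(c1ccccc1)C(C)(C)C | intermediate (not isolated)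
7 | tert-butyl{[(3R,4E)-6-{[tert-butyl(diphenyl)silyl]oxy}-3-ethenyl-3,5-dimethylhex-4-en-1-yl]oxy}dimethylsilane | C=C[C@@](/C=C(\C)CO[Si](c1ccccc1)(c1ccccc1)C(C)(C)C)(C)CCO[Si](C)(C)C(C)(C)C | intermediate
8 | (3R,4E)-6-{[tert-butyl(diphenyl)silyl]oxy}-3-ethenyl-3,5-dimethylhex-4-en-1-ol | C=C[C@@](/C=C(\C)CO[Si](c1ccccc1)(c1ccccc1)C(C)(C)C)(C)CCO | intermediate
9 | (3R,4E)-6-{[tert-butyl(diphenyl)silyl]oxy}-3-ethenyl-3,5-dimethylhex-4-enal | C=C[C@@](/C=C(\C)CO[Si](c1ccccc1)(c1ccccc1)C(C)(C)C)(C)CC=O | intermediate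
10 | 2,2-dimethoxyacetaldehyde | COC(OC)C=O | starting material
11 | tert-butyl prop-2-enoate | C=CC(=O)OC(C)(C)C | starting material
12 | tert-butyl 3-hydroxy-4,4-dimethoxy-2-methylidenebutanoate (racemic) | C=C(C(O)C(OC)OC)C(=O)OC(C)(C)C | intermediate
13 | tert-butyl 3-(acetyloxy)-4,4-dimethoxy-2-methylidenebutanoate (racemic) | C=C(C(OC(C)=O)C(OC)OC)C(=O)OC(C)(C)C | intermediate
14 | tert-butyl (2E)-4,4-dimethoxy-2-[(4,4,5,5-tetramethyl-1,3,2-dioxaborolan-2-yl)methyl]but-2-enoate | COC(OC)/C=C(\CB1OC(C)(C)C(C)(C)O1)C(=O)OC(C)(C)C | intermediate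
15 | tert-butyl (3R,4R,6R,7E)-9-{[tert-butyl(diphenyl)silyl]oxy}-3-(dimethoxymethyl)-6-ethenyl-6,8-dimethyl-2-methylidene-4-[(4,4,5,5-tetramethyl-1,3,2-dioxaborolan-2-yl)oxy]non-7-enoate | C=C[C@@](/C=C(\C)CO[Si](c1ccccc1)(c1ccccc1)C(C)(C)C)(C)C[C@@H](OB1OC(C)(C)C(C)(C)O1)[C@@H](C(=C)C(=O)OC(C)(C)C)C(OC)OC | intermediate (not isolated)
16 | tert-butyl (3R,4R,6R,7E)-9-{[tert-butyl(diphenyl)silyl]oxy}-6-ethenyl-3-formyl-6,8-dimethyl-2-methylidene-4-[(4,4,5,5-tetramethyl-1,3,2-dioxaborolan-2-yl)oxy]non-7-enoate | C=C[C@@](/C=C(\C)CO[Si](c1ccccc1)(c1ccccc1)C(C)(C)C)(C)C[C@@H](OB1OC(C)(C)C(C)(C)O1)[C@@H](C(=C)C(=O)OC(C)(C)C)C=O | intermediate (not isolated)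
17 | tert-butyl 2-[(1S,2R,3S,4R,6R)-3-(3-{[tert-butyl(diphenyl)silyl]oxy}prop-1-en-2-yl)-4-ethenyl-2-hydroxy-4-methyl-6-[(4,4,5,5-tetramethyl-1,3,2-dioxaborolan-2-yl)oxy]cyclohexyl]prop-2-enoate | C=C[C@@]1(C)C[C@@H](OB2OC(C)(C)C(C)(C)O2)[C@@H](C(=C)C(=O)OC(C)(C)C)[C@H](O)[C@@H]1C(=C)CO[Si](c1ccccc1)(c1ccccc1)C(C)(C)C | intermediate (not isolated)
18 | tert-butyl 2-[(1R,2R,3S,4R,6R)-3-(3-{[tert-butyl(diphenyl)silyl]oxy}prop-1-en-2-yl)-4-ethenyl-2,6-dihydroxy-4-methylcyclohexyl]prop-2-enoate | C=C[C@@]1(C)C[C@@H](O)[C@@H](C(=C)C(=O)OC(C)(C)C)[C@H](O)[C@@H]1C(=C)CO[Si](c1ccccc1)(c1ccccc1)C(C)(C)C | intermediate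
19 | 2-[bis(2,2,2-trifluoroethoxy)phosphoryl]propanoic acid | CC(C(=O)O)P(=O)(OCC(F)(F)F)OCC(F)(F)F | starting material
20 | tert-butyl 2-[(1S,2R,3S,4R,6R)-6-({2-[bis(2,2,2-trifluoroethoxy)phosphoryl]propanoyl}oxy)-3-(3-{[tert-butyl(diphenyl)silyl]oxy}prop-1-en-2-yl)-4-ethenyl-2-hydroxy-4-methylcyclohexyl]prop-2-enoate (epimer mixture at the phosphonate-bearing carbon) | C=C[C@@]1(C)C[C@@H](OC(=O)C(C)P(=O)(OCC(F)(F)F)OCC(F)(F)F)[C@@H](C(=C)C(=O)OC(C)(C)C)[C@H](O)[C@@H]1C(=C)CO[Si](c1ccccc1)(c1ccccc1)C(C)(C)C | intermediate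
21 | 2-oxoethyl acetate | CC(=O)OCC=O | starting material
22 | tert-butyl 2-[(1S,2R,3S,4R,6R)-6-{[(2Z)-4-(acetyloxy)-2-methylbut-2-enoyl]oxy}-3-(3-{[tert-butyl(diphenyl)silyl]oxy}prop-1-en-2-yl)-4-ethenyl-2-hydroxy-4-methylcyclohexyl]prop-2-enoate | C=C[C@@]1(C)C[C@@H](OC(=O)/C(C)=C\COC(C)=O)[C@@H](C(=C)C(=O)OC(C)(C)C)[C@H](O)[C@@H]1C(=C)CO[Si](c1ccccc1)(c1ccccc1)C(C)(C)C | intermediate
23 | trimethylsilyl 2-[(1R,2R,3S,4R,6R)-6-{[(2Z)-4-(acetyloxy)-2-methylbut-2-enoyl]oxy}-3-(3-{[tert-butyl(diphenyl)silyl]oxy}prop-1-en-2-yl)-4-ethenyl-4-methyl-2-[(trimethylsilyl)oxy]cyclohexyl]prop-2-enoate | C=C[C@@]1(C)C[C@@H](OC(=O)/C(C)=C\COC(C)=O)[C@@H](C(=C)C(=O)O[Si](C)(C)C)[C@H](O[Si](C)(C)C)[C@@H]1C(=C)CO[Si](c1ccccc1)(c1ccccc1)C(C)(C)C | intermediate (not isolated)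
24 | 2-[(1S,2R,3S,4R,6R)-6-{[(2Z)-4-(acetyloxy)-2-methylbut-2-enoyl]oxy}-4-ethenyl-2-hydroxy-3-(3-hydroxyprop-1-en-2-yl)-4-methylcyclohexyl]prop-2-enoic acid (CNP0261293.1) | C=C[C@@]1(C)C[C@@H](OC(=O)/C(C)=C\COC(C)=O)[C@@H](C(=C)C(=O)O)[C@H](O)[C@@H]1C(=C)CO | target

Total step count: 12 (steps 1–5 make the aldehyde fragment, steps 6–8 the boronate linchpin, steps 9–12 are the union and end game).
Longest linear sequence: 9 steps (1, 2, 3, 4, 5, 9, 10, 11, 12).

Steps most likely to fail

Step 9 (bears the label). Several processes may go wrong.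
- The electron-poor boronate may react sluggishly or with poor face selectivity; if the sense of induction is opposite, the enantiomeric acid is used.
- The β,γ-unsaturated aldehyde may isomerise into conjugation and lose the C7 centre.
- Hydrogen may be transferred from the silyloxymethyl group, or a chelated chair (after loss of the borate cap) may deliver the wrong C5 or C6 configuration.
- The preferred chair also has to accept an axial acrylate arm and a methyl/carbonyl 1,3-diaxial contact.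

The fallback uses established reactions only, sets out from 9 and 12 and returns at 18. Alcohol 12 is converted with N-bromosuccinimide and Me2S, with allylic transposition, into tert-butyl (2Z)-2-(bromomethyl)-4,4-dimethoxybut-2-enoate F1. Indium-mediated Barbier allylation of 9 with F1 (In powder, THF/H2O) gives the syn hydroxy ester tert-butyl (3R,4R,6R,7E)-9-{[tert-butyl(diphenyl)silyl]oxy}-3-(dimethoxymethyl)-6-ethenyl-4-hydroxy-6,8-dimethyl-2-methylidenenon-7-enoate F2; catalyst control of C8 is given up here, so the C8-epimeric syn adduct has to be removed by chromatography. Iodine-catalysed acetal exchange in acetone frees the hydroxy aldehyde tert-butyl (3R,4R,6R,7E)-9-{[tert-butyl(diphenyl)silyl]oxy}-6-ethenyl-3-formyl-4-hydroxy-6,8-dimethyl-2-methylidenenon-7-enoate F3. Me2AlCl in CH2Cl2 at −78 °C then closes the ring by the type-one carbonyl-ene reaction to 18.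

Step 3. Methyl instead of alkenyl may be transferred from the mixed alane, the zirconium-containing carboalumination medium may erode the enantioselectivity, or SN2 may compete with SN2′ at the hindered trisubstituted alkene. The fallback replaces the aluminium nucleophile by an isolated boron one; it sets out from 5 (through alane 6) and returns at 7. Alane 6 is quenched with 2-methoxy-4,4,5,5-tetramethyl-1,3,2-dioxaborolane to give, after purification, tert-butyl{[(2E)-2-methyl-3-(4,4,5,5-tetramethyl-1,3,2-dioxaborolan-2-yl)prop-2-en-1-yl]oxy}diphenylsilane F4. F4 is coupled with phosphate 4 under carbene–copper catalysis with alkoxide activation (CuCl, the same chiral imidazolinium sulfonate, NaOMe, THF) to give 7.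

Step 11. The Z-selectivity may erode, the enolisable α-acetoxy aldehyde may self-condense or lose its acetyl group, or the base may engage the free C6 hydroxyl. The fallback takes the Z geometry from a ring instead of an olefination; it sets out from 18 and returns at 22.
- Commercial 3-methylfuran-2(5H)-one is opened with LiOH to lithium (2Z)-4-hydroxy-2-methylbut-2-enoate F5.
- F5 is silylated twice (tert-butyldimethylsilyl chloride, imidazole, DMF) to tert-butyl(dimethyl)silyl (2Z)-4-{[tert-butyl(dimethyl)silyl]oxy}-2-methylbut-2-enoate F6.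
- The silyl ester is cleaved selectively (K2CO3, MeOH/H2O) to (2Z)-4-{[tert-butyl(dimethyl)silyl]oxy}-2-methylbut-2-enoic acid F7.
- Carbodiimide esterification of 18 at O8 with F7 gives tert-butyl 2-[(1S,2R,3S,4R,6R)-6-{[(2Z)-4-{[tert-butyl(dimethyl)silyl]oxy}-2-methylbut-2-enoyl]oxy}-3-(3-{[tert-butyl(diphenyl)silyl]oxy}prop-1-en-2-yl)-4-ethenyl-2-hydroxy-4-methylcyclohexyl]prop-2-enoate F8.
- Buffered HF·pyridine at 0 °C removes only the primary tert-butyldimethylsilyl ether to give tert-butyl 2-[(1S,2R,3S,4R,6R)-3-(3-{[tert-butyl(diphenyl)silyl]oxy}prop-1-en-2-yl)-4-ethenyl-2-hydroxy-6-{[(2Z)-4-hydroxy-2-methylbut-2-enoyl]oxy}-4-methylcyclohexyl]prop-2-enoate F9.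
- F9 is acetylated at once (Ac2O, pyridine) to 22 before it can lactonise.

Further compounds
F1 | step 9 | tert-butyl (2Z)-2-(bromomethyl)-4,4-dimethoxybut-2-enoate | COC(OC)/C=C(\CBr)C(=O)OC(C)(C)C
F2 | step 9 | tert-butyl (3R,4R,6R,7E)-9-{[tert-butyl(diphenyl)silyl]oxy}-3-(dimethoxymethyl)-6-ethenyl-4-hydroxy-6,8-dimethyl-2-methylidenenon-7-enoate | C=C[C@@](/C=C(\C)CO[Si](c1ccccc1)(c1ccccc1)C(C)(C)C)(C)C[C@@H](O)[C@@H](C(=C)C(=O)OC(C)(C)C)C(OC)OC
F3 | step 9 | tert-butyl (3R,4R,6R,7E)-9-{[tert-butyl(diphenyl)silyl]oxy}-6-ethenyl-3-formyl-4-hydroxy-6,8-dimethyl-2-methylidenenon-7-enoate | C=C[C@@](/C=C(\C)CO[Si](c1ccccc1)(c1ccccc1)C(C)(C)C)(C)C[C@@H](O)[C@@H](C(=C)C(=O)OC(C)(C)C)C=O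
F4 | step 3 | tert-butyl{[(2E)-2-methyl-3-(4,4,5,5-tetramethyl-1,3,2-dioxaborolan-2-yl)prop-2-en-1-yl]oxy}diphenylsilane | CC1(C)OB(/C=C(\C)CO[Si](c2ccccc2)(c2ccccc2)C(C)(C)C)OC1(C)C
F5 | step 11 | lithium (2Z)-4-hydroxy-2-methylbut-2-enoate | [Li+].[O-]C(=O)/C(C)=C\CO
F6 | step 11 | tert-butyl(dimethyl)silyl (2Z)-4-{[tert-butyl(dimethyl)silyl]oxy}-2-methylbut-2-enoate | CC(C)(C)[Si](C)(C)OC(=O)/C(C)=C\CO[Si](C)(C)C(C)(C)C
F7 | step 11 | (2Z)-4-{[tert-butyl(dimethyl)silyl]oxy}-2-methylbut-2-enoic acid | OC(=O)/C(C)=C\CO[Si](C)(C)C(C)(C)C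
F8 | step 11 | tert-butyl 2-[(1S,2R,3S,4R,6R)-6-{[(2Z)-4-{[tert-butyl(dimethyl)silyl]oxy}-2-methylbut-2-enoyl]oxy}-3-(3-{[tert-butyl(diphenyl)silyl]oxy}prop-1-en-2-yl)-4-ethenyl-2-hydroxy-4-methylcyclohexyl]prop-2-enoate | C=C[C@@]1(C)C[C@@H](OC(=O)/C(C)=C\CO[Si](C)(C)C(C)(C)C)[C@@H](C(=C)C(=O)OC(C)(C)C)[C@H](O)[C@@H]1C(=C)CO[Si](c1ccccc1)(c1ccccc1)C(C)(C)C
F9 | step 11 | tert-butyl 2-[(1S,2R,3S,4R,6R)-3-(3-{[tert-butyl(diphenyl)silyl]oxy}prop-1-en-2-yl)-4-ethenyl-2-hydroxy-6-{[(2Z)-4-hydroxy-2-methylbut-2-enoyl]oxy}-4-methylcyclohexyl]prop-2-enoate | C=C[C@@]1(C)C[C@@H](OC(=O)/C(C)=C\CO)[C@@H](C(=C)C(=O)OC(C)(C)C)[C@H](O)[C@@H]1C(=C)CO[Si](c1ccccc1)(c1ccccc1)C(C)(C)C
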